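in all of them: solid electrophile 0.099 M
- epsilon: nucleophile 1.1 equiv; buffer base 3 equiv; buffer acid 0.10 equiv; the very flask that is asked about, followed so far
- flask: nucleophile 1.10 equiv; buffer base 3.00 equiv; buffer acid 0.100 equiv; time 40 h

epsilon run (percent of the solid electrophile charged)

| time / h | solid electrophile / % | target / % |
|---|---|---|
| 1.00 | 95.6 | 1.1 |
| 1.50 | 95.1 | 0 |
| 2.50 | 91.7 | 2.4 |
| 4.00 | 86.8 | 0 |
| 8.00 | 79.6 | 0 |
| 12.0 | 71.7 | 0.4 |

(each reading ± 1 percentage point)

1. part of the solid electrophile that has reacted (what has only dissolved counts as not reacted) at 40 h
2. pH of the solution at 40 h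

- at the start none of the solid electrophile is in solution
- what has only dissolved of solid electrophile counts as not reacted
- the earlier runs do not show the pH; that part of a forecast is a guess

1. The buffer acid is a small charge, 0.100 equiv against 3.00 equiv of buffer base, and no run shows the pH, so the pH remains a guess. Conversion can be reckoned.

2. With 71.7% of solid electrophile standing at 12.0 h, first-order loss gives a dissolution time of 36.1 h.

3. Extreme one: capture is instantaneous and dissolution is the rate-limiting step. Conversion then equals solid lost, 67.0% at 40 h. At 12.0 h that extreme requires 28.3% reacted, but target reads 0.4%. Extreme two: dissolved material never reacts, and conversion is zero.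

4. Between them lies slow capture, measured here by exposure, the time integral of the dissolved fraction, 15.8 h. Nucleophile is charged at 1.10 equiv and is consumed, so conversion proportional to exposure is a rough scaling, not a pseudo-first-order law.

5. Exposure at 12.0 h is 1.79 h. If target records what has reacted, its reading there gives 3.53% at 40 h, and the highest target reading, 2.4%, gives 21.2%. This reckoning commits to that range.

6. The forecast gives 6% (1.5% to 30%) and pH 9 (6.5 to 11.5), holding that “most of this loss looks like dissolution, not reaction”.

7. The flask gives 14.5% and pH 8.62.

    electrophile + nucleophile → acid + target + leaving group (k = 0.189 /M/h)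
    protonated nucleophile ⇌ nucleophile + acid, settled at all times (K = 1.30 × 10⁻⁸ M)
    buffer acid ⇌ buffer base + acid, settled at all times (K = 5.00 × 10⁻⁸ M)
    solid electrophile ⇌ electrophile, rate k4*(cs4 - [electrophile]) while solid is left; crystals form when [electrophile] > cs4 (solubility = 49.0 mM, k = 0.0653 /h)
    nucleophile ⇌ dormant form (K = 0.520, k = 0.0265 /h)
    target → over-reaction product (k = 0.165 /h)

8. At 11.8 h target is made 1.51 times as fast as it is used up, and at 40.0 h that ratio is 0.990; target stands at 2.55% beside 12.0% of over-reaction product. The result per unit of exposure is 0.00916 /h. For the same recipe read at 15 h, exposure is 2.73 h, which at that figure gives 2.50%; the computed conversion is 3.95%, a higher 0.0145 /h per unit of exposure, with nucleophile at 68.4% of its charge there against 50.4% at 40.0 h.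

The runs were computed with made-up constants; noise was put on by code.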